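With the 28-membered ring numbered from the propyl-bearing carbon C1 through O2 and the ester carbonyl C3 round to N27 and the amide carbonyl C28, the route rests on disconnecting the disubstituted E-alkene C16=C17 of the C16–C19 diene, which is carried as the triple bond of a 1,3-enyne. Ring-closing alkyne metathesis of an open-chain diyne forms the C16–C17 bond and the macrocycle in a single operation, leaving the preset Z-alkene C18=C19 untouched; trans-hydrosilylation and protodesilylation then deliver the E-alkene. The precursor is an ester- and amide-linked chain with methyl-capped alkynes at C15 and C18, silyl ethers at C11 and C25 and a C22/C23 acetonide.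

Key step: step 25

Assumption 1: fragment carbons carry the numbers they have in the target ring (C1 to C28).
Assumption 2: in the ligand-controlled steps 7 and 16 the ligand or alkaloid enantiomer is the one expected to give the stated configuration; the mirror-image ligand or pseudo-enantiomeric alkaloid would be used if the sense proved opposite.
Assumption 3: silicon in 38 is drawn on C17; the C16 regioisomer would lead to the same diene.

Step 1
Reactants: 1 3-methoxyprop-1-yne
Product: 2 (E)-2-bromo-1-iodo-3-methoxyprop-1-ene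
Conditions: IBr (1.05 equiv), CH2Cl2, −78 → 0 °C, dark
Reagents that add atoms: iodine monobromide, BrI
Why: Electrophilic anti-addition of I–Br to the terminal alkyne (halogen addition through a bridged iodonium ion opened by bromide at the internal carbon) should give the E-dihalide with iodine on the terminal carbon.

Step 2
Reactants: 2 (E)-2-bromo-1-iodo-3-methoxyprop-1-ene
Product: 3 (E)-2-bromo-1-methoxyhex-2-en-4-yne
Conditions: propyne (3 equiv), Pd(PPh3)2Cl2 (3 mol %), CuI (6 mol %), i-Pr2NH, THF, −20 → 20 °C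
Reagents that add atoms: propyne, CC#C
Why: Sonogashira coupling should occur only at the more reactive and less hindered C–I bond with retention of geometry, placing the propynyl group trans to bromine and cis to CH2OMe.

Step 3
Reactants: 4 2-deoxy-D-ribose
Product: 5 2-deoxy-3,4-O-isopropylidene-D-erythro-pentopyranose
Conditions: 2-methoxypropene (1.3 equiv), TsOH·H2O (cat.), DMF, 0 °C
Reagents that add atoms: 2-methoxypropene, COC(C)=C
Why: Kinetic acetalisation of the cis-3,4-diol of the pyranose form gives the cis-fused dioxolane and leaves the anomeric hydroxyl free, the two stereocentres (future C22 and C23) coming unchanged from the sugar.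

Step 4
Reactants: 5 2-deoxy-3,4-O-isopropylidene-D-erythro-pentopyranose
Product: 6 [(4R,5S)-2,2-dimethyl-5-(3-methylbut-2-en-1-yl)-1,3-dioxolan-4-yl]methanol
Conditions: i-PrPPh3I (2.5 equiv), n-BuLi (2.4 equiv), THF, 0 °C; then 5, 0 → 20 °C
Reagents that add atoms: isopropyltriphenylphosphonium iodide, CC(C)[P+](c1ccccc1)(c1ccccc1)c1ccccc1.[I-]
Why: Wittig olefination of the open-chain aldehyde tautomer of the lactol with the non-stabilised isopropylidene ylide installs a trisubstituted alkene as a masked C25 aldehyde and frees the C21 primary alcohol.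

Step 5
Reactants: 6 [(4R,5S)-2,2-dimethyl-5-(3-methylbut-2-en-1-yl)-1,3-dioxolan-4-yl]methanol
Product: 8 (4S,5R)-2,2-dimethyl-4-(3-methylbut-2-en-1-yl)-5-vinyl-1,3-dioxolane, via aldehyde 7 (not isolated)
Conditions: Dess–Martin periodinane, NaHCO3, CH2Cl2, 0 °C; filter; then Ph3PCH3Br, KN(SiMe3)2, THF, −78 → 0 °C
Reagents that add atoms: methyltriphenylphosphonium bromide, C[P+](c1ccccc1)(c1ccccc1)c1ccccc1.[Br-]
Why: Buffered Dess–Martin oxidation followed at once by Wittig methylenation with a salt-free ylide at low temperature converts the alcohol into the vinyl group before the cis-dioxolane α-alkoxy aldehyde can epimerise at C22.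

Step 6
Reactants: 8 (4S,5R)-2,2-dimethyl-4-(3-methylbut-2-en-1-yl)-5-vinyl-1,3-dioxolane
Product: 9 2-[(4S,5R)-2,2-dimethyl-5-vinyl-1,3-dioxolan-4-yl]acetaldehyde
Conditions: O3 (1.0 equiv, Sudan Red 7B end point), pyridine (3 equiv), CH2Cl2, −78 °C
Reagents that add atoms: ozone, [O-][O+]=O
Why: Ozonolysis in the presence of pyridine (direct, reductant-free cleavage) should select the electron-rich trisubstituted alkene over the vinyl group, which is deactivated by the allylic acetal oxygen.

Step 7
Reactants: 9 2-[(4S,5R)-2,2-dimethyl-5-vinyl-1,3-dioxolan-4-yl]acetaldehyde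
Product: 10 (2S)-1-[(4S,5R)-2,2-dimethyl-5-vinyl-1,3-dioxolan-4-yl]-3-nitropropan-2-ol
Conditions: MeNO2 (10 equiv), Cu(OAc)2·H2O (5 mol %), indane-fused bis(oxazoline) ligand (5.5 mol %), EtOH, 20 °C
Reagents that add atoms: nitromethane, C[N+](=O)[O-]
Why: The copper–bis(oxazoline)-catalysed asymmetric Henry reaction adds the nitronate to the Re face of the aldehyde under catalyst control, setting the (S)-carbinol at C25 under nearly neutral conditions that should spare the β-alkoxy aldehyde from elimination.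

Step 8
Reactants: 10 (2S)-1-[(4S,5R)-2,2-dimethyl-5-vinyl-1,3-dioxolan-4-yl]-3-nitropropan-2-ol
Product: 11 tert-butyldimethylsilyl ether of 10
Conditions: TBSOTf (1.2 equiv), 2,6-lutidine (2 equiv), CH2Cl2, −78 °C
Reagents that add atoms: tert-butyldimethylsilyl triflate, CC(C)(C)[Si](C)(C)OS(=O)(=O)C(F)(F)F
Why: Silyl ether formation with the triflate and a hindered base at low temperature should outrun retro-nitroaldol cleavage.

Step 9
Reactants: 11 tert-butyldimethylsilyl ether of 10
Product: 12 (2S)-2-(tert-butyldimethylsilyloxy)-3-[(4S,5R)-2,2-dimethyl-5-vinyl-1,3-dioxolan-4-yl]propan-1-amine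
Conditions: Zn dust (20 equiv), AcOH, THF, 0 → 20 °C; aq. NaHCO3
Reagents that add atoms: none
Why: Dissolving-metal reduction of the aliphatic nitro group with zinc in acetic acid gives the primary amine and leaves the vinyl group, silyl ether and acetonide alone.

Step 10
Reactants: 12 (2S)-2-(tert-butyldimethylsilyloxy)-3-[(4S,5R)-2,2-dimethyl-5-vinyl-1,3-dioxolan-4-yl]propan-1-amine; 13 (S)-2-hydroxypentanoic acid
Product: 14 vinyl hydroxy amide (C1 to C28 amide bond formed)
Conditions: EDC·HCl (1.3 equiv), HOBt (1.3 equiv), i-Pr2NEt, CH2Cl2, 0 → 20 °C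
Reagents that add atoms: none
Why: Carbodiimide/HOBt amide coupling acylates the primary amine chemoselectively in the presence of the much less nucleophilic secondary hydroxyl, and HOBt limits epimerisation at C1.

Step 11
Reactants: 14 vinyl hydroxy amide; 3 (E)-2-bromo-1-methoxyhex-2-en-4-yne
Product: 16 east alcohol carrying the methyl-capped (Z)-enyne, via alkylborane 15 (not isolated)
Conditions: 9-BBN (3.5 equiv), THF, 0 → 20 °C; then 3, Pd(dppf)Cl2 (10 mol %), AsPh3 (10 mol %), Cs2CO3 (3 equiv), DMF/H2O, 20 °C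
Reagents that add atoms: none
Why: Anti-Markovnikov hydroboration of the only alkene with 9-BBN (the hydroxyl being borylated transiently) and B-alkyl Suzuki–Miyaura coupling with the alkenyl bromide with retention of configuration forms the C19–C20 bond and gives the Z-configured C18=C19 alkene.

Step 12
Reactants: 17 (E)-pent-2-en-1-ol
Product: 18 [(2S,3S)-3-ethyloxiran-2-yl]methanol
Conditions: Ti(OiPr)4 (10 mol %), L-(+)-diisopropyl tartrate (12 mol %), t-BuOOH, 4 Å MS, CH2Cl2, −20 °C
Reagents that add atoms: tert-butyl hydroperoxide, CC(C)(C)OO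
Why: Sharpless asymmetric epoxidation of the E-allylic alcohol with the L-(+)-tartrate ligand delivers oxygen to one face and sets both epoxide centres as (2S,3S).

Step 13
Reactants: 18 [(2S,3S)-3-ethyloxiran-2-yl]methanol
Product: 19 (2R,3S)-3-ethylhex-4-yne-1,2-diol
Conditions: propyne, n-BuLi, toluene, −78 → 0 °C; Et2AlCl, 0 °C; then 18, 0 → 20 °C; aq. Rochelle salt
Reagents that add atoms: propyne, CC#C
Why: Regioselective C3 opening of the 2,3-epoxy alcohol by the alkynylalane, delivered through the aluminium alkoxide with SN2 inversion, installs the propynyl group and sets the future C15 stereocentre.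

Step 14
Reactants: 19 (2R,3S)-3-ethylhex-4-yne-1,2-diol
Product: 22 (3R)-3-ethylhex-4-yn-1-ol, via enyne 20 (not isolated), via alkylborane 21 (not isolated)
Conditions: PPh3, I2, imidazole, toluene, 80 °C; silica plug (pentane); then 9-BBN (1.05 equiv), THF, 0 → 20 °C; NaOH, H2O2, 0 °C
Reagents that add atoms: hydrogen peroxide, OO
Why: Garegg–Samuelsson deoxygenation of the vicinal diol gives the volatile terminal alkene, which is kept in solution and undergoes hydroboration–oxidation at the monosubstituted alkene in preference to the internal alkyne, the C15 centre not being involved.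

Step 15
Reactants: 22 (3R)-3-ethylhex-4-yn-1-ol
Product: 23 (4R)-6-bromo-4-ethylhex-2-yne
Conditions: CBr4 (1.3 equiv), PPh3 (1.4 equiv), CH2Cl2, 0 °C
Reagents that add atoms: carbon tetrabromide, BrC(Br)(Br)Br
Why: Appel bromination converts the primary alcohol into the bromide under neutral conditions without touching the alkyne or the stereocentre.

Step 16
Reactants: 24 meso-2,4-dimethylglutaric anhydride
Product: 25 (2R,4S)-5-methoxy-2,4-dimethyl-5-oxopentanoic acid
Conditions: MeOH (10 equiv), quinidine (1.1 equiv), toluene, −55 °C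
Reagents that add atoms: methanol, CO
Why: Cinchona alkaloid-mediated desymmetrising methanolysis opens one of the two enantiotopic carbonyl groups of the meso anhydride, fixing both methyl-bearing stereocentres (future C4 and C6) in one step.

Step 17
Reactants: 25 (2R,4S)-5-methoxy-2,4-dimethyl-5-oxopentanoic acid
Product: 26 methyl (2S,4R)-5-hydroxy-2,4-dimethylpentanoate
Conditions: BH3·SMe2 (1.1 equiv), THF, −10 → 20 °C; MeOH
Reagents that add atoms: none
Why: Borane reduces the free carboxylic acid chemoselectively in the presence of the methyl ester, and the hydroxy ester is used without delay to avoid lactonisation.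

Step 18
Reactants: 26 methyl (2S,4R)-5-hydroxy-2,4-dimethylpentanoate
Product: 28 methyl (2S,4R)-2,4-dimethylhex-5-enoate, via aldehyde 27 (not isolated)
Conditions: Dess–Martin periodinane, NaHCO3, CH2Cl2, 0 °C; filter; then Ph3PCH3Br, KN(SiMe3)2, THF, −78 → 0 °C
Reagents that add atoms: methyltriphenylphosphonium bromide, C[P+](c1ccccc1)(c1ccccc1)c1ccccc1.[Br-]
Why: Dess–Martin oxidation and immediate low-temperature Wittig methylenation give the terminal alkene while limiting enolisation of the α-methyl aldehyde (future C6).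

Step 19
Reactants: 28 methyl (2S,4R)-2,4-dimethylhex-5-enoate; 29 (R)-2-(but-3-en-1-yl)oxirane
Product: 30 methyl (2S,4R,5E)-2,4-dimethyl-8-[(2R)-oxiran-2-yl]oct-5-enoate
Conditions: 29 (3 equiv), second-generation Hoveyda–Grubbs catalyst RuCl2(H2IMes)(=CH-C6H4-2-OiPr) (5 mol %), CH2Cl2, 40 °C
Reagents that add atoms: none
Why: Olefin cross-metathesis between the α-branched alkene and an excess of the unhindered epoxy alkene, driven by loss of ethene, joins C7 to C8 and brings in the C11 stereocentre from the enantiopure epoxide, which the ruthenium carbene tolerates.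

Step 20
Reactants: 30 methyl (2S,4R,5E)-2,4-dimethyl-8-[(2R)-oxiran-2-yl]oct-5-enoate
Product: 31 methyl (2S,4S)-2,4-dimethyl-8-[(2R)-oxiran-2-yl]octanoate
Conditions: H2 (1 atm), Pt/C (5 %), EtOAc, 20 °C
Reagents that add atoms: none
Why: Heterogeneous catalytic hydrogenation over platinum saturates the disubstituted alkene of either geometry without hydrogenolysis of the aliphatic epoxide.

Step 21
Reactants: 31 methyl (2S,4S)-2,4-dimethyl-8-[(2R)-oxiran-2-yl]octanoate; 23 (4R)-6-bromo-4-ethylhex-2-yne
Product: 33 methyl (2S,4S,9R,13R)-13-ethyl-9-hydroxy-2,4-dimethylhexadec-14-ynoate, via Grignard reagent 32 (not isolated)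
Conditions: 23, Mg, THF, 20 °C; then 31, CuI (10 mol %), THF, −40 °C; aq. NH4Cl
Reagents that add atoms: none
Why: Copper-catalysed Grignard opening of the terminal epoxide at its CH2 carbon (SN2 through an organocuprate) forms the C12–C13 bond at low temperature faster than addition to the α-branched methyl ester and leaves C11 unchanged.

Step 22
Reactants: 33 methyl (2S,4S,9R,13R)-13-ethyl-9-hydroxy-2,4-dimethylhexadec-14-ynoate
Product: 34 tert-butyldimethylsilyl ether of 33
Conditions: TBSOTf (1.3 equiv), 2,6-lutidine (2.5 equiv), CH2Cl2, −78 → 0 °C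
Reagents that add atoms: tert-butyldimethylsilyl triflate, CC(C)(C)[Si](C)(C)OS(=O)(=O)C(F)(F)F
Why: Silyl ether formation at the only hydroxyl proceeds cleanly with the reactive triflate.

Step 23
Reactants: 34 tert-butyldimethylsilyl ether of 33
Product: 35 west acid (2S,4S,9R,13R)-9-(tert-butyldimethylsilyloxy)-13-ethyl-2,4-dimethylhexadec-14-ynoic acid
Conditions: LiOH·H2O (5 equiv), THF/MeOH/H2O, 20 °C; 1 M HCl to pH 4
Reagents that add atoms: lithium hydroxide, [Li+].[OH-]
Why: Saponification of the methyl ester at room temperature should give the acid without appreciable epimerisation at the α-methyl centre or loss of the secondary silyl ether.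

Step 24
Reactants: 35 west acid; 16 east alcohol carrying the methyl-capped (Z)-enyne
Product: 36 seco diyne (C3 ester of the C1 hydroxyl)
Conditions: 2,4,6-Cl3C6H2COCl (1.5 equiv), Et3N (3 equiv), DMAP (2 equiv), toluene, 20 °C
Reagents that add atoms: none
Why: Yamaguchi esterification through the mixed 2,4,6-trichlorobenzoic anhydride and DMAP acylates the hindered secondary hydroxyl of the α-hydroxy amide with retention at C1, the amide N–H being unreactive.

Step 25
Reactants: 36 seco diyne
Product: 37 protected 28-membered macrocyclic 16-yne-18-ene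
Conditions: [Mo(≡CC6H4OMe-4)(OSiPh3)3] (20 mol %), 5 Å MS, toluene (2 mM), 25 → 60 °C
Reagents that add atoms: none
Why: The molybdenum alkylidyne adds to one propynyl terminus by [2+2] cycloaddition to a metallacyclobutadiene, cycloreverts to a substrate-bound alkylidyne, and repeats the sequence on the second alkyne so that the C16≡C17 bond forms and 2-butyne is released. The closest known reaction type is ring-closing alkyne metathesis of methyl-capped diynes to macrocyclic 1,3-enynes with silanolate-supported molybdenum alkylidynes. The 28-membered ring (C1 to C28) is closed end to end by joining the alkyne carbons C16 and C17, a macrocyclisation in which the new triple bond lies inside the ring. No stereocentre is created, and the Z geometry of C18=C19 set in step 11 is preserved because the catalyst does not engage alkenes. The step needs chemoselectivity for the two alkynes over the alkene, ester, amide N–H and silyl ethers, which this class of alkylidyne provides, and ring closure over oligomerisation, which is secured by 2 mM dilution and by the sieves, which take up 2-butyne and pull the equilibria towards the ring.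

Step 26
Reactants: 37 protected macrocyclic 16-yne-18-ene
Product: 38 (16Z)-17-(benzyldimethylsilyl)-16,18-diene macrocycle
Conditions: BnMe2SiH (1.5 equiv), [Cp*Ru(MeCN)3]PF6 (10 mol %), CH2Cl2, 0 → 20 °C
Reagents that add atoms: benzyldimethylsilane, C[SiH](C)Cc1ccccc1
Why: Ruthenium-catalysed trans-hydrosilylation adds H and Si to opposite sides of the triple bond, so the C16=C17 alkene will be E after desilylation whichever alkyne carbon carries silicon, and the trisubstituted alkene is not touched.

Step 27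
Reactants: 38 (16Z)-17-(benzyldimethylsilyl)-16,18-diene macrocycle
Product: 39 (16E,18Z)-diene macrocycle with free C11 and C25 hydroxyls and the C22/C23 acetonide
Conditions: Bu4NF (6 equiv), THF, 20 → 40 °C
Reagents that add atoms: none
Why: Fluoride-induced protodesilylation of the dienylsilane proceeds with retention of alkene geometry, and the same reagent cleaves both tert-butyldimethylsilyl ethers.

Step 28
Reactants: 39 (16E,18Z)-diene macrocycle with the C22/C23 acetonide
Product: 40 CNP0221503.3
Conditions: AcOH/H2O/THF (3:1:1), 20 → 40 °C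
Reagents that add atoms: none
Why: Mild acid-catalysed hydrolysis of the isopropylidene acetal frees the C22/C23 diol without ionising the allylic methyl ether or isomerising the E,Z-diene.

Compound list
1 | 3-methoxyprop-1-yne | COCC#C | starting material
2 | (E)-2-bromo-1-iodo-3-methoxyprop-1-ene | I/C=C(/Br)COC | intermediate
3 | (E)-2-bromo-1-methoxyhex-2-en-4-yne | CC#C/C=C(/Br)COC | intermediate
4 | 2-deoxy-D-ribose | O=CC[C@H](O)[C@H](O)CO | starting material
5 | 2-deoxy-3,4-O-isopropylidene-D-erythro-pentopyranose (anomer mixture) | OC1C[C@@H]2OC(C)(C)O[C@@H]2CO1 | intermediate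
6 | [(4R,5S)-2,2-dimethyl-5-(3-methylbut-2-en-1-yl)-1,3-dioxolan-4-yl]methanol | CC(C)=CC[C@@H]1OC(C)(C)O[C@@H]1CO | intermediate
7 | (4S,5S)-2,2-dimethyl-5-(3-methylbut-2-en-1-yl)-1,3-dioxolane-4-carbaldehyde | CC(C)=CC[C@@H]1OC(C)(C)O[C@@H]1C=O | intermediate
8 | (4S,5R)-2,2-dimethyl-4-(3-methylbut-2-en-1-yl)-5-vinyl-1,3-dioxolane | CC(C)=CC[C@@H]1OC(C)(C)O[C@@H]1C=C | intermediate
9 | 2-[(4S,5R)-2,2-dimethyl-5-vinyl-1,3-dioxolan-4-yl]acetaldehyde | O=CC[C@@H]1OC(C)(C)O[C@@H]1C=C | intermediate
10 | (2S)-1-[(4S,5R)-2,2-dimethyl-5-vinyl-1,3-dioxolan-4-yl]-3-nitropropan-2-ol | O=[N+]([O-])C[C@@H](O)C[C@@H]1OC(C)(C)O[C@@H]1C=C | intermediate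
11 | tert-butyl{[(2S)-1-[(4S,5R)-2,2-dimethyl-5-vinyl-1,3-dioxolan-4-yl]-3-nitropropan-2-yl]oxy}dimethylsilane | O=[N+]([O-])C[C@@H](O[Si](C)(C)C(C)(C)C)C[C@@H]1OC(C)(C)O[C@@H]1C=C | intermediate
12 | (2S)-2-(tert-butyldimethylsilyloxy)-3-[(4S,5R)-2,2-dimethyl-5-vinyl-1,3-dioxolan-4-yl]propan-1-amine | NC[C@@H](O[Si](C)(C)C(C)(C)C)C[C@@H]1OC(C)(C)O[C@@H]1C=C | intermediate
13 | (S)-2-hydroxypentanoic acid | CCC[C@H](O)C(=O)O | starting material
14 | (2S)-N-[(2S)-2-(tert-butyldimethylsilyloxy)-3-[(4S,5R)-2,2-dimethyl-5-vinyl-1,3-dioxolan-4-yl]propyl]-2-hydroxypentanamide | CCC[C@H](O)C(=O)NC[C@@H](O[Si](C)(C)C(C)(C)C)C[C@@H]1OC(C)(C)O[C@@H]1C=C | intermediate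
15 | C20 B-alkyl-9-borabicyclo[3.3.1]nonane of 14, hydroxyl as its 9-BBN borinate | CCC[C@H](OB3C4CCCC3CCC4)C(=O)NC[C@@H](O[Si](C)(C)C(C)(C)C)C[C@@H]1OC(C)(C)O[C@@H]1CCB5C6CCCC5CCC6 | intermediate
16 | (2S)-N-[(2S)-2-(tert-butyldimethylsilyloxy)-3-[(4S,5R)-5-[(3Z)-3-(methoxymethyl)hept-3-en-5-yn-1-yl]-2,2-dimethyl-1,3-dioxolan-4-yl]propyl]-2-hydroxypentanamide | CCC[C@H](O)C(=O)NC[C@@H](O[Si](C)(C)C(C)(C)C)C[C@@H]1OC(C)(C)O[C@@H]1CC/C(COC)=C/C#CC | intermediate
17 | (E)-pent-2-en-1-ol | CC/C=C/CO | starting material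
18 | [(2S,3S)-3-ethyloxiran-2-yl]methanol | CC[C@@H]1O[C@H]1CO | intermediate
19 | (2R,3S)-3-ethylhex-4-yne-1,2-diol | CC#C[C@H](CC)[C@@H](O)CO | intermediate
20 | (3R)-3-ethylhex-1-en-4-yne | CC#C[C@H](CC)C=C | intermediate
21 | 9-[(3R)-3-ethylhex-4-yn-1-yl]-9-borabicyclo[3.3.1]nonane | CC#C[C@H](CC)CCB1C2CCCC1CCC2 | intermediate
22 | (3R)-3-ethylhex-4-yn-1-ol | CC#C[C@H](CC)CCO | intermediate
23 | (4R)-6-bromo-4-ethylhex-2-yne | CC#C[C@H](CC)CCBr | intermediate
24 | meso-2,4-dimethylglutaric anhydride | C[C@H]1C[C@@H](C)C(=O)OC1=O | starting material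
25 | (2R,4S)-5-methoxy-2,4-dimethyl-5-oxopentanoic acid | COC(=O)[C@@H](C)C[C@@H](C)C(=O)O | intermediate
26 | methyl (2S,4R)-5-hydroxy-2,4-dimethylpentanoate | COC(=O)[C@@H](C)C[C@@H](C)CO | intermediate
27 | methyl (2S,4R)-2,4-dimethyl-5-oxopentanoate | COC(=O)[C@@H](C)C[C@@H](C)C=O | intermediate
28 | methyl (2S,4R)-2,4-dimethylhex-5-enoate | COC(=O)[C@@H](C)C[C@@H](C)C=C | intermediate
29 | (R)-2-(but-3-en-1-yl)oxirane | C=CCC[C@@H]1CO1 | starting material
30 | methyl (2S,4R,5E)-2,4-dimethyl-8-[(2R)-oxiran-2-yl]oct-5-enoate | COC(=O)[C@@H](C)C[C@@H](C)/C=C/CC[C@@H]1CO1 | intermediate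
31 | methyl (2S,4S)-2,4-dimethyl-8-[(2R)-oxiran-2-yl]octanoate | COC(=O)[C@@H](C)C[C@@H](C)CCCC[C@@H]1CO1 | intermediate
32 | [(3R)-3-ethylhex-4-yn-1-yl]magnesium bromide | CC#C[C@H](CC)CC[Mg]Br | intermediate
33 | methyl (2S,4S,9R,13R)-13-ethyl-9-hydroxy-2,4-dimethylhexadec-14-ynoate | COC(=O)[C@@H](C)C[C@@H](C)CCCC[C@@H](O)CCC[C@@H](CC)C#CC | intermediate
34 | methyl (2S,4S,9R,13R)-9-(tert-butyldimethylsilyloxy)-13-ethyl-2,4-dimethylhexadec-14-ynoate | COC(=O)[C@@H](C)C[C@@H](C)CCCC[C@@H](O[Si](C)(C)C(C)(C)C)CCC[C@@H](CC)C#CC | intermediate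
35 | (2S,4S,9R,13R)-9-(tert-butyldimethylsilyloxy)-13-ethyl-2,4-dimethylhexadec-14-ynoic acid | OC(=O)[C@@H](C)C[C@@H](C)CCCC[C@@H](O[Si](C)(C)C(C)(C)C)CCC[C@@H](CC)C#CC | intermediate
36 | seco diyne: ester of 35 with the C1 hydroxyl of 16 (propynyl groups at C15 and C18, silyl ethers at C11 and C25, C22/C23 acetonide) | CC#C[C@H](CC)CCC[C@H](O[Si](C)(C)C(C)(C)C)CCCC[C@H](C)C[C@H](C)C(=O)O[C@@H](CCC)C(=O)NC[C@@H](O[Si](C)(C)C(C)(C)C)C[C@@H]1OC(C)(C)O[C@@H]1CC/C(COC)=C/C#CC | intermediate
37 | protected 28-membered macrocycle with the C16≡C17 triple bond and the (18Z)-alkene | CCC[C@@H]1OC(=O)[C@@H](C)C[C@@H](C)CCCC[C@@H](O[Si](C)(C)C(C)(C)C)CCC[C@@H](CC)C#C/C=C(\COC)CC[C@H]2OC(C)(C)O[C@H]2C[C@H](O[Si](C)(C)C(C)(C)C)CNC1=O | intermediate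
38 | (16Z,18Z)-17-(benzyldimethylsilyl)-16,18-diene macrocycle, otherwise protected as 37 | CCC[C@@H]1OC(=O)[C@@H](C)C[C@@H](C)CCCC[C@@H](O[Si](C)(C)C(C)(C)C)CCC[C@@H](CC)/C=C(\[Si](C)(C)Cc3ccccc3)/C=C(\COC)CC[C@H]2OC(C)(C)O[C@H]2C[C@H](O[Si](C)(C)C(C)(C)C)CNC1=O | intermediate
39 | (16E,18Z)-diene macrocycle with free C11 and C25 hydroxyls and the C22/C23 acetonide | CCC[C@@H]1OC(=O)[C@@H](C)C[C@@H](C)CCCC[C@@H](O)CCC[C@@H](CC)/C=C/C=C(\COC)CC[C@H]2OC(C)(C)O[C@H]2C[C@H](O)CNC1=O | intermediate
40 | CNP0221503.3 (1S,4S,6S,11R,15R,16E,18Z,22R,23S,25S) | CCC[C@@H]1OC(=O)[C@@H](C)C[C@@H](C)CCCC[C@@H](O)CCC[C@@H](CC)/C=C/C=C(\COC)CC[C@@H](O)[C@@H](O)C[C@H](O)CNC1=O | target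

Total step count: 28. Longest linear sequence: 14 steps (steps 3 to 11, then 24 to 28, from 2-deoxy-D-ribose).

Steps most likely to fail

Step 25. Oligomerisation by intermolecular diyne metathesis may outcompete ring closure, or the closure may stall short of completion. The fallback sets out from 16 and 34 and closes the ring by lactonisation instead. Compound 16 would be acetylated (Ac2O, pyridine, DMAP) to the acetate F1. F1 and an excess of 34 would be joined by intermolecular alkyne cross-metathesis with the same alkylidyne at 0.1 M over 5 Å sieves, giving the open-chain enyne ester F2. LiOH would cleave both the acetate and the methyl ester to the seco hydroxy acid F3. Yamaguchi macrolactonisation under high dilution (2,4,6-trichlorobenzoyl chloride, Et3N, then slow addition to DMAP in toluene) would form the O2–C3 bond and come back to the route at 37.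

Step 7. Facial selectivity in the nitroaldol addition may be poor if catalyst and substrate preferences are mismatched, and retro-nitroaldol cleavage or β-elimination of the aldehyde may compete. The fallback sets out from 9. Corey–Chaykovsky methylenation (Me3SI, KN(SiMe3)2, THF) would give the terminal epoxide as a mixture of C25 epimers. Hydrolytic kinetic resolution with the (salen)Co(OAc) enantiomer that hydrolyses the (25R) epimer would leave the epoxide F4. Opening at the CH2 carbon with NaN3/NH4Cl would give the azido alcohol F5, silylation with TBSOTf the azido silyl ether F6, and Staudinger reduction (PPh3, THF/H2O) would come back to the route at 12.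

Step 21. The Grignard reagent may add to the methyl ester in competition with epoxide opening. The fallback sets out from 31 and removes the ester before the organometallic step. Saponification with LiOH would give the epoxy acid F7. Conversion into its magnesium carboxylate with i-PrMgCl at −40 °C and copper-catalysed opening with 32 would give the hydroxy acid F8. Silylation with excess TBSOTf/2,6-lutidine would give the silyl ester F9, and selective cleavage of the silyl ester with K2CO3 in aqueous MeOH would come back to the route at 35.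

Further compounds
F1 | step 25 | (2S)-1-{[(2S)-2-(tert-butyldimethylsilyloxy)-3-[(4S,5R)-5-[(3Z)-3-(methoxymethyl)hept-3-en-5-yn-1-yl]-2,2-dimethyl-1,3-dioxolan-4-yl]propyl]amino}-1-oxopentan-2-yl acetate | CCC[C@H](OC(C)=O)C(=O)NC[C@@H](O[Si](C)(C)C(C)(C)C)C[C@@H]1OC(C)(C)O[C@@H]1CC/C(COC)=C/C#CC
F2 | step 25 | open-chain C16≡C17 enyne: methyl ester at C3, acetate at the C1 oxygen, silyl ethers at C11 and C25, C22/C23 acetonide | COC(=O)[C@@H](C)C[C@@H](C)CCCC[C@@H](O[Si](C)(C)C(C)(C)C)CCC[C@@H](CC)C#C/C=C(\COC)CC[C@H]1OC(C)(C)O[C@H]1C[C@H](O[Si](C)(C)C(C)(C)C)CNC(=O)[C@H](CCC)OC(C)=O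
F3 | step 25 | seco hydroxy acid (free C3 acid and C1 hydroxyl) of the open-chain enyne | OC(=O)[C@@H](C)C[C@@H](C)CCCC[C@@H](O[Si](C)(C)C(C)(C)C)CCC[C@@H](CC)C#C/C=C(\COC)CC[C@H]1OC(C)(C)O[C@H]1C[C@H](O[Si](C)(C)C(C)(C)C)CNC(=O)[C@H](CCC)O
F4 | step 7 | (4S,5R)-2,2-dimethyl-4-{[(2S)-oxiran-2-yl]methyl}-5-vinyl-1,3-dioxolane | C1O[C@H]1C[C@@H]2OC(C)(C)O[C@@H]2C=C
F5 | step 7 | (2S)-1-azido-3-[(4S,5R)-2,2-dimethyl-5-vinyl-1,3-dioxolan-4-yl]propan-2-ol | [N-]=[N+]=NC[C@@H](O)C[C@@H]1OC(C)(C)O[C@@H]1C=C
F6 | step 7 | tert-butyldimethylsilyl ether of F5 | [N-]=[N+]=NC[C@@H](O[Si](C)(C)C(C)(C)C)C[C@@H]1OC(C)(C)O[C@@H]1C=C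
F7 | step 21 | (2S,4S)-2,4-dimethyl-8-[(2R)-oxiran-2-yl]octanoic acid | OC(=O)[C@@H](C)C[C@@H](C)CCCC[C@@H]1CO1
F8 | step 21 | (2S,4S,9R,13R)-13-ethyl-9-hydroxy-2,4-dimethylhexadec-14-ynoic acid | OC(=O)[C@@H](C)C[C@@H](C)CCCC[C@@H](O)CCC[C@@H](CC)C#CC
F9 | step 21 | tert-butyldimethylsilyl ester of 35 | CC(C)(C)[Si](C)(C)OC(=O)[C@@H](C)C[C@@H](C)CCCC[C@@H](O[Si](C)(C)C(C)(C)C)CCC[C@@H](CC)C#CC
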